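**Plan**

- Retrosynthesis: the two CH2OH groups go back to methyl esters. Ring B is then cut at C1–C8a and C1–C2, which removes C1 as a one-carbon unit and leaves an aryl bromide carrying the C4–C3–C2 chain.
- Enabling feature: C1 is a benzhydryl-type CH bonded to C8a of ring A, to the 3,4-dimethoxyphenyl ring and to C2. It can therefore arrive as the aldehyde carbon of veratraldehyde in carbene form, inserted between an aryl–palladium bond at C8a and a carbon nucleophile at C2.
- Forward: a Stobbe condensation joins the succinate chain to ring A and fixes the (E)-alkene C3=C4. One palladium-catalysed [5+1] annulation with veratraldehyde tosylhydrazone closes ring B, and ester reduction ends the route.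
- Stereochemistry: C1 is set in the annulation by a chiral bisphosphine on palladium. C2 settles trans to the C1 aryl group by enolisation under the same basic conditions, and the final reduction touches neither centre.

Key step: step 4

Assumption: the sense of induction of the bisphosphine in step 4 cannot be assigned in advance; the enantiomer of the ligand is chosen so that the (1R) series arises.

**Step 1**
Reactants: 1 2-bromo-3,4,5-trimethoxybenzaldehyde; 2 dimethyl succinate
Product: 4 (E)-4-(2-bromo-3,4,5-trimethoxyphenyl)-3-(methoxycarbonyl)but-3-enoic acid, via paraconate lactone 3 (not isolated)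
Conditions: NaOMe (2 equiv), MeOH, reflux; then aq. HCl
Reagents that add atoms: none
Why: Stobbe condensation, in which the succinate enolate adds to the aldehyde, the alkoxide lactonises onto the distal ester to give 3, and E1cB opening of the lactone gives the (E)-alkylidene half-ester with the aryl group trans to the conjugated ester and hence cis to the CH2 arm.

**Step 2**
Reactants: 4 (E)-4-(2-bromo-3,4,5-trimethoxyphenyl)-3-(methoxycarbonyl)but-3-enoic acid
Product: 5 dimethyl (E)-2-(2-bromo-3,4,5-trimethoxybenzylidene)succinate
Conditions: MeOH, H2SO4 (cat.), reflux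
Reagents that add atoms: methanol, CO
Why: Fischer esterification of the non-conjugated acid, which leaves the aryl bromide, the methyl ethers and the (E)-alkene untouched and also converts any diacid carried over from step 1 into the same diester.

**Step 3**
Reactants: 6 veratraldehyde (3,4-dimethoxybenzaldehyde); 7 p-toluenesulfonohydrazide
Product: 8 (E)-N'-(3,4-dimethoxybenzylidene)-4-methylbenzenesulfonohydrazide (veratraldehyde N-tosylhydrazone)
Conditions: MeOH, 60 °C; cool and filter
Reagents that add atoms: none
Why: Condensation of an aromatic aldehyde with a sulfonyl hydrazide gives the crystalline (E)-N-tosylhydrazone, the bench-stable source of the diazo compound needed in step 4.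

**Step 4**
Reactants: 5 dimethyl (E)-2-(2-bromo-3,4,5-trimethoxybenzylidene)succinate; 8 veratraldehyde N-tosylhydrazone
Product: 10 dimethyl (1R,2S)-1-(3,4-dimethoxyphenyl)-6,7,8-trimethoxy-1,2-dihydronaphthalene-2,3-dicarboxylate, via aryldiazomethane 9 (not isolated)
Conditions: Pd2(dba)3 (2.5 mol %), DTBM-SEGPHOS (6 mol %, the enantiomer that gives the drawn configuration at C1), LiOtBu (2.3 equiv), 8 (1.4 equiv), 1,4-dioxane, 90 °C, argon
Reagents that add atoms: none
Why: Proposed new method: zerovalent palladium carrying the bisphosphine inserts into the C8a–Br bond of 5 while LiOtBu turns 8 into diazo compound 9 (Bamford–Stevens), 9 forms an arylpalladium carbene, migration of the ring A aryl group onto the carbene carbon makes C1–C8a and leaves a cationic η3-benzhydryl palladium complex that has no β-hydrogen, and the lithium dienolate formed at the CH2CO2Me arm attacks C1 to make C1–C2 and release zerovalent palladium. The closest known reaction type is the palladium-catalysed coupling of aryl halides with N-tosylhydrazones through carbene migratory insertion in which the benzyl- or allylpalladium so formed is captured by a tethered soft nucleophile, alongside asymmetric benzylic substitution through η3-benzyl palladium complexes. Ring B closes by a 6-exo-tet alkylation (C2 onto C1, palladium leaving outside the ring), possible because the (E)-alkene C3=C4 holds ring A and the nucleophilic arm cis. C1 is controlled by the chiral bisphosphine, either through the face of the carbene that accepts the aryl group or through selection between interconverting η3-benzhydryl diastereomers that the dienolate opens with inversion, and C2 is under thermodynamic control, reversible enolisation leaving the 1,2-trans diester in which the C1 aryl group and the C2 ester lie on opposite faces. The step needs carbene transfer to outrun direct arylation of the enolate at C8a (an indene closure) and needs α- and not γ-attack of the dienolate: the doubly ortho-substituted arylpalladium is slow to couple with a hindered enolate but open to the small diazo compound, which is supplied in excess, and the γ-carbon C4 is already bonded to ring A and cannot reach C1. Base is limited to little more than the two equivalents that the equation consumes, so that the product is not left in strong base that could shift the C3=C4 double bond.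

**Step 5**
Reactants: 10 dimethyl (1R,2S)-1-(3,4-dimethoxyphenyl)-6,7,8-trimethoxy-1,2-dihydronaphthalene-2,3-dicarboxylate
Product: 11 [(1R,2S)-1-(3,4-dimethoxyphenyl)-6,7,8-trimethoxy-1,2-dihydronaphthalene-2,3-diyl]dimethanol
Conditions: i-Bu2AlH (5 equiv), CH2Cl2, −78 to 0 °C; aq. potassium sodium tartrate
Reagents that add atoms: none
Why: Ester reduction with i-Bu2AlH, an electrophilic aluminium hydride that takes both the saturated and the conjugated ester to primary alcohols by 1,2-delivery without touching C3=C4, the cold non-basic medium leaving C1 and C2 as set in step 4.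

**Compound list**

1 | 2-bromo-3,4,5-trimethoxybenzaldehyde | COc1cc(C=O)c(Br)c(OC)c1OC | starting material
2 | dimethyl succinate | COC(=O)CCC(=O)OC | starting material
3 | methyl 2-(2-bromo-3,4,5-trimethoxyphenyl)-5-oxooxolane-3-carboxylate (paraconate lactone, racemic mixture of diastereomers) | COC(=O)C1CC(=O)OC1c1cc(OC)c(OC)c(OC)c1Br | intermediate
4 | (E)-4-(2-bromo-3,4,5-trimethoxyphenyl)-3-(methoxycarbonyl)but-3-enoic acid | OC(=O)C/C(C(=O)OC)=C\c1cc(OC)c(OC)c(OC)c1Br | intermediate
5 | dimethyl (E)-2-(2-bromo-3,4,5-trimethoxybenzylidene)succinate | COC(=O)C/C(C(=O)OC)=C\c1cc(OC)c(OC)c(OC)c1Br | intermediate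
6 | veratraldehyde (3,4-dimethoxybenzaldehyde) | COc1ccc(C=O)cc1OC | starting material
7 | p-toluenesulfonohydrazide | Cc1ccc(S(=O)(=O)NN)cc1 | starting material
8 | (E)-N'-(3,4-dimethoxybenzylidene)-4-methylbenzenesulfonohydrazide | COc1ccc(/C=N/NS(=O)(=O)c2ccc(C)cc2)cc1OC | intermediate
9 | 4-(diazomethyl)-1,2-dimethoxybenzene | COc1ccc(C=[N+]=[N-])cc1OC | intermediate
10 | dimethyl (1R,2S)-1-(3,4-dimethoxyphenyl)-6,7,8-trimethoxy-1,2-dihydronaphthalene-2,3-dicarboxylate (1,2-trans) | COc1ccc([C@@H]2c3c(cc(OC)c(OC)c3OC)C=C(C(=O)OC)[C@H]2C(=O)OC)cc1OC | intermediate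
11 | [(1R,2S)-1-(3,4-dimethoxyphenyl)-6,7,8-trimethoxy-1,2-dihydronaphthalene-2,3-diyl]dimethanol (1,2-trans) | COc1ccc([C@@H]2c3c(cc(OC)c(OC)c3OC)C=C(CO)[C@H]2CO)cc1OC | target

**Totals**

Total step count: 5. Longest linear sequence: 4 steps (1, 2, 4, 5).

**Steps most likely to fail**

Step 4. Three processes could defeat it:
- The arylpalladium bromide may be consumed by direct enolate arylation or protodebromination before the carbene is transferred.
- The ligand may discriminate poorly between the two faces at C1.
- The base may shift the C3=C4 double bond towards C1 and erase both stereocentres.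

The fallback uses known chemistry, sets out from 6 and 2, and returns at 10:
- Veratraldehyde 6 and dimethyl succinate 2 would be joined by Stobbe condensation (NaOMe, MeOH) to (E)-4-(3,4-dimethoxyphenyl)-3-(methoxycarbonyl)but-3-enoic acid F1.
- Fischer esterification (MeOH, H2SO4) would give dimethyl (E)-2-(3,4-dimethoxybenzylidene)succinate F2.
- A second Stobbe condensation with commercial 3,4,5-trimethoxybenzaldehyde would give (2E,3E)-2-(3,4-dimethoxybenzylidene)-3-(methoxycarbonyl)-4-(3,4,5-trimethoxyphenyl)but-3-enoic acid F3.
- Esterification would give dimethyl (2E,3E)-2-(3,4-dimethoxybenzylidene)-3-(3,4,5-trimethoxybenzylidene)succinate F4.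
- CF3SO3H in CH2Cl2, the acid-mediated cyclisation of 2,3-dibenzylidenesuccinates to trans-1-aryl-1,2-dihydronaphthalenes, should close ring B. The trimethoxyphenyl ring, activated by an ortho and a para methoxy group, should attack the benzylic cation stabilised by the 3,4-dimethoxyphenyl ring. This would give racemic dimethyl (1RS,2SR)-1-(3,4-dimethoxyphenyl)-6,7,8-trimethoxy-1,2-dihydronaphthalene-2,3-dicarboxylate F5.
- Separation of the enantiomers by preparative HPLC on a chiral stationary phase would return to 10.

Step 1. The lactone opening may give an (E)/(Z) mixture, or the condensation may be slowed by the ortho bromine, with loss of aldehyde to base-induced side reactions. The fallback sets out from 1 and returns at 5. Aldehyde 1 would be olefinated in toluene at reflux with the stabilised ylide dimethyl 2-(triphenyl-λ5-phosphanylidene)succinate F6, made from triphenylphosphine and dimethyl maleate. This (E)-selective Wittig reaction gives 5 directly and replaces steps 1 and 2.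

Step 5. Hydride may add in conjugate fashion to the aryl-substituted enoate, or an aluminium enolate may form at C2 with epimerisation or double-bond shift. The fallback sets out from 10 and returns at 11. Both esters would be cleaved under near-neutral conditions with Me3SnOH in 1,2-dichloroethane at 80 °C to (1R,2S)-1-(3,4-dimethoxyphenyl)-6,7,8-trimethoxy-1,2-dihydronaphthalene-2,3-dicarboxylic acid F7. The diacid would then be reduced with BH3·SMe2 in THF at 0 °C, which takes carboxylic acids through acyloxyboranes faster than it adds to the electron-poor trisubstituted alkene.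

**Further compounds**

F1 | step 4 | (E)-4-(3,4-dimethoxyphenyl)-3-(methoxycarbonyl)but-3-enoic acid | OC(=O)C/C(C(=O)OC)=C\c1ccc(OC)c(OC)c1
F2 | step 4 | dimethyl (E)-2-(3,4-dimethoxybenzylidene)succinate | COC(=O)C/C(C(=O)OC)=C\c1ccc(OC)c(OC)c1
F3 | step 4 | (2E,3E)-2-(3,4-dimethoxybenzylidene)-3-(methoxycarbonyl)-4-(3,4,5-trimethoxyphenyl)but-3-enoic acid | COc1ccc(/C=C(/C(=O)O)\C(C(=O)OC)=C/c2cc(OC)c(OC)c(OC)c2)cc1OC
F4 | step 4 | dimethyl (2E,3E)-2-(3,4-dimethoxybenzylidene)-3-(3,4,5-trimethoxybenzylidene)succinate | COc1ccc(/C=C(/C(=O)OC)\C(C(=O)OC)=C/c2cc(OC)c(OC)c(OC)c2)cc1OC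
F5 | step 4 | racemic dimethyl (1RS,2SR)-1-(3,4-dimethoxyphenyl)-6,7,8-trimethoxy-1,2-dihydronaphthalene-2,3-dicarboxylate (both trans enantiomers) | COc1ccc([C@@H]2c3c(cc(OC)c(OC)c3OC)C=C(C(=O)OC)[C@H]2C(=O)OC)cc1OC.COc1ccc([C@H]2c3c(cc(OC)c(OC)c3OC)C=C(C(=O)OC)[C@@H]2C(=O)OC)cc1OC
F6 | step 1 | dimethyl 2-(triphenyl-λ5-phosphanylidene)succinate | COC(=O)CC(=P(c1ccccc1)(c1ccccc1)c1ccccc1)C(=O)OC
F7 | step 5 | (1R,2S)-1-(3,4-dimethoxyphenyl)-6,7,8-trimethoxy-1,2-dihydronaphthalene-2,3-dicarboxylic acid | COc1ccc([C@@H]2c3c(cc(OC)c(OC)c3OC)C=C(C(=O)O)[C@H]2C(=O)O)cc1OC
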